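**Assumption:** the presumed biosynthesis closes the oxane by conjugate (oxa-Michael/SN2′-type) addition of the primary C6 hydroxyl of an acyclic precursor to C2 of the carboxyl-activated olefin. Locants used: oxane O1, C2 (acrylate-bearing), C3, C4, C5 (side-chain-bearing), C6 (OCH2).

## Retrosynthetic overview

1. The target comes from an ethyl acrylate carrying the diol as a cyclic carbonate; one LiOH step frees both.
2. The oxane is the only ring of the target and is formed last: the C6–OH of an acyclic lactol adds 6-exo to C2 of an alkylidene phosphonoacetate made in the flask, and the resulting phosphonate is methylenated to the acrylate in the same pot.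
3. The lactol comes from a C19 aldehyde: organocatalytic α-hydroxymethylation sets C5 and adds C6, then a formyl-Wittig/Cu–H sequence adds C3–C2.
4. The syn-diol comes from CO2 insertion into a (2R,3R)-epoxide with retention (a temporary dioxolanone ring, formed in step 3).
5. The epoxide comes from Sharpless epoxidation of (E,E)-farnesol; its C1 is joined to a three-carbon acetal Grignard reagent through the triflate.

## Route

**Step 1**
Reactants: 1 (2E,6E)-farnesol
Product: 2 [(2R,3R)-3-[(3E)-4,8-dimethylnona-3,7-dien-1-yl]-3-methyloxiran-2-yl]methanol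
Conditions: Ti(OiPr)4 (5 mol%), D-(−)-DET (6 mol%), t-BuOOH, 4 Å MS, CH2Cl2, −20 °C
Reagents that add atoms: tert-butyl hydroperoxide, CC(C)(C)OO
Why: Katsuki–Sharpless asymmetric epoxidation touches only the allylic olefin; D-(−)-tartrate gives the (2R,3R) series (L-(+)-DET is established to give 2S,3S with geraniol and farnesol), which fixes both carbinol configurations of the later diol.

**Step 2**
Reactants: 2 [(2R,3R)-3-[(3E)-4,8-dimethylnona-3,7-dien-1-yl]-3-methyloxiran-2-yl]methanol; 3 2-(2-bromoethyl)-1,3-dioxolane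
Product: 6 2-{3-[(2R,3R)-3-[(3E)-4,8-dimethylnona-3,7-dien-1-yl]-3-methyloxiran-2-yl]propyl}-1,3-dioxolane, via epoxy triflate 4 (not isolated), via Grignard reagent 5 (not isolated)
Conditions: Tf2O, 2,6-lutidine, CH2Cl2, −78 °C; crude 4 in Et2O added to 5 (from 3, Mg, THF, 25 °C), CuBr·SMe2 (10 mol%), −78 → −30 °C
Reagents that add atoms: trifluoromethanesulfonic anhydride, O=S(=O)(OS(=O)(=O)C(F)(F)F)C(F)(F)F (triflyl group in 4 only); magnesium, [Mg] (in 5 only)
Why: Copper(I)-catalysed Grignard–triflate cross-coupling (Kotsuki type) displaces the primary triflate much faster than the hindered trisubstituted epoxide is opened; no stereocentre is touched.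

**Step 3**
Reactants: 6 2-{3-[(2R,3R)-3-[(3E)-4,8-dimethylnona-3,7-dien-1-yl]-3-methyloxiran-2-yl]propyl}-1,3-dioxolane
Product: 7 (4R,5R)-4-[(3E)-4,8-dimethylnona-3,7-dien-1-yl]-5-[3-(1,3-dioxolan-2-yl)propyl]-4-methyl-1,3-dioxolan-2-one
Conditions: CO2 (1 MPa), Al(III) aminotris(phenolate) (2 mol%), PPNCl (5 mol%), MEK, 80 °C
Reagents that add atoms: carbon dioxide, O=C=O
Why: Lewis acid/halide-catalysed CO2–epoxide cycloaddition: chloride opens the epoxide at the secondary carbon with inversion, the tertiary alkoxide is carboxylated, and the carbonate displaces chloride with a second inversion, so both C–O configurations are retained (a cis-hydroxylation equivalent giving the syn-diol pattern).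

**Step 4**
Reactants: 7 (4R,5R)-4-[(3E)-4,8-dimethylnona-3,7-dien-1-yl]-5-[3-(1,3-dioxolan-2-yl)propyl]-4-methyl-1,3-dioxolan-2-one
Product: 8 4-[(4R,5R)-5-[(3E)-4,8-dimethylnona-3,7-dien-1-yl]-5-methyl-2-oxo-1,3-dioxolan-4-yl]butanal
Conditions: PPTS (20 mol%), acetone/H2O 4:1, 60 °C
Reagents that add atoms: water, O
Why: Mild acid-catalysed acetal hydrolysis; the cyclic carbonate and the trisubstituted olefins are stable to PPTS.

**Step 5**
Reactants: 8 4-[(4R,5R)-5-[(3E)-4,8-dimethylnona-3,7-dien-1-yl]-5-methyl-2-oxo-1,3-dioxolan-4-yl]butanal; 9 2-(triphenyl-λ5-phosphanylidene)acetaldehyde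
Product: 11 (2E,4S)-6-[(4R,5R)-5-[(3E)-4,8-dimethylnona-3,7-dien-1-yl]-5-methyl-2-oxo-1,3-dioxolan-4-yl]-4-(hydroxymethyl)hex-2-enal, via hydroxymethyl aldehyde 10 (not isolated)
Conditions: (S)-α,α-diphenylprolinol TMS ether (20 mol%), 37% aq. HCHO, pH 7 phosphate buffer, PhMe, rt; phases separated, organic layer washed (aq. NH4Cl); then 9 (1.1 equiv), PhMe, 40 °C
Reagents that add atoms: formaldehyde, C=O
Why: Enamine-catalysed α-hydroxymethylation (Boeckman): the diphenyl(silyloxy)methyl group shields one enamine face, so formaldehyde adds to give the (2R)-aldehyde 10, which sets oxane C5 and installs C6; immediate Wittig trapping with the stabilised ylide gives the E-enal before the labile α-centre can epimerise.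

**Step 6**
Reactants: 11 (2E,4S)-6-[(4R,5R)-5-[(3E)-4,8-dimethylnona-3,7-dien-1-yl]-5-methyl-2-oxo-1,3-dioxolan-4-yl]-4-(hydroxymethyl)hex-2-enal
Product: 13 (4R,5R)-4-[(3E)-4,8-dimethylnona-3,7-dien-1-yl]-5-{2-[(3S)-6-hydroxyoxan-3-yl]ethyl}-4-methyl-1,3-dioxolan-2-one (lactol; anomer mixture), via open-chain hydroxy aldehyde 12 (not isolated)
Conditions: [(Ph3P)CuH]6 (0.25 equiv), H2O (3 equiv), THF/PhH, rt
Reagents that add atoms: none
Why: Stryker conjugate reduction delivers hydride only to the enal β-carbon under neutral conditions (no dienamine pathway, so the γ-stereocentre is safe), leaving isolated trisubstituted olefins and the carbonate untouched; the δ-hydroxy aldehyde closes to the lactol.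

**Step 7 (key ring-forming step)**
Reactants: 13 (4R,5R)-4-[(3E)-4,8-dimethylnona-3,7-dien-1-yl]-5-{2-[(3S)-6-hydroxyoxan-3-yl]ethyl}-4-methyl-1,3-dioxolan-2-one; 14 triethyl phosphonoacetate
Product: 17 ethyl 2-[(2R,5R)-5-{2-[(4R,5R)-5-[(3E)-4,8-dimethylnona-3,7-dien-1-yl]-5-methyl-2-oxo-1,3-dioxolan-4-yl]ethyl}oxan-2-yl]prop-2-enoate (2,5-trans; the C5 label changes only through CIP priorities), via alkylidene phosphonoacetate 15 (not isolated), via oxanyl phosphonoacetate 16 (not isolated)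
Conditions: 14 (1.5 equiv), ethylenediammonium diacetate (10 mol%), 4 Å MS, PhMe, 45 °C; then K2CO3 (3 equiv), THF, rt, 2 h; then 37% aq. HCHO (5 equiv), rt
Reagents that add atoms: formaldehyde, C=O
Why: Proposed new method: Knoevenagel condensation of the open-chain aldehyde with the phosphonoacetate gives the doubly activated alkene 15, the free C6–OH adds 6-exo-trig to C2 to give 16 (reversible under carbonate, so the chair with both C2 and C5 substituents equatorial, i.e. 2,5-trans with C2 = R, should dominate, expected ≥8:1), and the same phosphonate carbanion undergoes Horner–Wadsworth–Emmons methylenation with formaldehyde, which fixes C2 and creates the acrylate; the closest known reaction types are Lehnert-type Knoevenagel condensations of phosphonoacetates, Knoevenagel/oxa-Michael C-glycosidation of lactols, and Villiéras methylenation of α-phosphono esters.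

**Step 8**
Reactants: 17 ethyl 2-[(2R,5R)-5-{2-[(4R,5R)-5-[(3E)-4,8-dimethylnona-3,7-dien-1-yl]-5-methyl-2-oxo-1,3-dioxolan-4-yl]ethyl}oxan-2-yl]prop-2-enoate
Product: 18 2-[(2R,5S)-5-[(3R,4R,7E)-3,4-dihydroxy-4,8,12-trimethyltrideca-7,11-dien-1-yl]oxan-2-yl]prop-2-enoic acid (target, CNP0285744.2)
Conditions: LiOH·H2O (6 equiv), THF/H2O 3:1, rt → 40 °C; then 1 M HCl to pH 3
Reagents that add atoms: lithium hydroxide, [Li+].[OH-]
Why: Saponification cleaves the ethyl ester and the cyclic carbonate at the acyl carbons only, so all four stereocentres are untouched; omitting methanol avoids alkoxide addition to the acrylate.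

## Compound list

1 | (2E,6E)-farnesol [(2E,6E)-3,7,11-trimethyldodeca-2,6,10-trien-1-ol] | OC/C=C(\C)CC/C=C(\C)CCC=C(C)C | starting material
2 | [(2R,3R)-3-[(3E)-4,8-dimethylnona-3,7-dien-1-yl]-3-methyloxiran-2-yl]methanol | OC[C@H]1O[C@]1(C)CC/C=C(\C)CCC=C(C)C | intermediate
3 | 2-(2-bromoethyl)-1,3-dioxolane | BrCCC1OCCO1 | starting material
4 | [(2R,3R)-3-[(3E)-4,8-dimethylnona-3,7-dien-1-yl]-3-methyloxiran-2-yl]methyl trifluoromethanesulfonate | FC(F)(F)S(=O)(=O)OC[C@H]1O[C@]1(C)CC/C=C(\C)CCC=C(C)C | intermediate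
5 | [2-(1,3-dioxolan-2-yl)ethyl]magnesium bromide | Br[Mg]CCC1OCCO1 | intermediate
6 | 2-{3-[(2R,3R)-3-[(3E)-4,8-dimethylnona-3,7-dien-1-yl]-3-methyloxiran-2-yl]propyl}-1,3-dioxolane | C1COC(CCC[C@H]2O[C@]2(C)CC/C=C(\C)CCC=C(C)C)O1 | intermediate
7 | (4R,5R)-4-[(3E)-4,8-dimethylnona-3,7-dien-1-yl]-5-[3-(1,3-dioxolan-2-yl)propyl]-4-methyl-1,3-dioxolan-2-one | C1COC(CCC[C@H]2OC(=O)O[C@]2(C)CC/C=C(\C)CCC=C(C)C)O1 | intermediate
8 | 4-[(4R,5R)-5-[(3E)-4,8-dimethylnona-3,7-dien-1-yl]-5-methyl-2-oxo-1,3-dioxolan-4-yl]butanal | O=CCCC[C@H]1OC(=O)O[C@]1(C)CC/C=C(\C)CCC=C(C)C | intermediate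
9 | 2-(triphenyl-λ5-phosphanylidene)acetaldehyde | O=CC=P(c1ccccc1)(c1ccccc1)c1ccccc1 | starting material
10 | (2R)-4-[(4R,5R)-5-[(3E)-4,8-dimethylnona-3,7-dien-1-yl]-5-methyl-2-oxo-1,3-dioxolan-4-yl]-2-(hydroxymethyl)butanal | O=C[C@@H](CO)CC[C@H]1OC(=O)O[C@]1(C)CC/C=C(\C)CCC=C(C)C | intermediate
11 | (2E,4S)-6-[(4R,5R)-5-[(3E)-4,8-dimethylnona-3,7-dien-1-yl]-5-methyl-2-oxo-1,3-dioxolan-4-yl]-4-(hydroxymethyl)hex-2-enal | O=C/C=C/[C@@H](CO)CC[C@H]1OC(=O)O[C@]1(C)CC/C=C(\C)CCC=C(C)C | intermediate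
12 | (4S)-6-[(4R,5R)-5-[(3E)-4,8-dimethylnona-3,7-dien-1-yl]-5-methyl-2-oxo-1,3-dioxolan-4-yl]-4-(hydroxymethyl)hexanal | O=CCC[C@@H](CO)CC[C@H]1OC(=O)O[C@]1(C)CC/C=C(\C)CCC=C(C)C | intermediate
13 | (4R,5R)-4-[(3E)-4,8-dimethylnona-3,7-dien-1-yl]-5-{2-[(3S)-6-hydroxyoxan-3-yl]ethyl}-4-methyl-1,3-dioxolan-2-one | OC1CC[C@H](CC[C@H]2OC(=O)O[C@]2(C)CC/C=C(\C)CCC=C(C)C)CO1 | intermediate
14 | triethyl phosphonoacetate [ethyl 2-(diethoxyphosphoryl)acetate] | CCOC(=O)CP(=O)(OCC)OCC | starting material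
15 | ethyl (6R)-2-(diethoxyphosphoryl)-8-[(4R,5R)-5-[(3E)-4,8-dimethylnona-3,7-dien-1-yl]-5-methyl-2-oxo-1,3-dioxolan-4-yl]-6-(hydroxymethyl)oct-2-enoate (E/Z) | CCOC(=O)C(=CCC[C@@H](CO)CC[C@H]1OC(=O)O[C@]1(C)CC/C=C(\C)CCC=C(C)C)P(=O)(OCC)OCC | intermediate
16 | ethyl 2-(diethoxyphosphoryl)-2-[(2R,5S)-5-{2-[(4R,5R)-5-[(3E)-4,8-dimethylnona-3,7-dien-1-yl]-5-methyl-2-oxo-1,3-dioxolan-4-yl]ethyl}oxan-2-yl]acetate (epimers at the P-bearing carbon) | CCOC(=O)C([C@H]1CC[C@H](CC[C@H]2OC(=O)O[C@]2(C)CC/C=C(\C)CCC=C(C)C)CO1)P(=O)(OCC)OCC | intermediate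
17 | ethyl 2-[(2R,5R)-5-{2-[(4R,5R)-5-[(3E)-4,8-dimethylnona-3,7-dien-1-yl]-5-methyl-2-oxo-1,3-dioxolan-4-yl]ethyl}oxan-2-yl]prop-2-enoate | C=C(C(=O)OCC)[C@H]1CC[C@H](CC[C@H]2OC(=O)O[C@]2(C)CC/C=C(\C)CCC=C(C)C)CO1 | intermediate
18 | 2-[(2R,5S)-5-[(3R,4R,7E)-3,4-dihydroxy-4,8,12-trimethyltrideca-7,11-dien-1-yl]oxan-2-yl]prop-2-enoic acid | C=C(C(=O)O)[C@H]1CC[C@H](CC[C@@H](O)[C@](C)(O)CC/C=C(\C)CCC=C(C)C)CO1 | target

## Step count and risk

Total step count: 8. Longest linear sequence: 8 (from farnesol; 3, 9 and 14 are bought).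

**Steps most likely to fail**

- **Step 3 (CO2 insertion with retention into a hindered trisubstituted epoxide).** It may be slow, or may leak through tertiary-carbon opening or Meinwald rearrangement. Fallback: set out from epoxy alcohol 2. Dess–Martin oxidation gives (2S,3R)-3-[(3E)-4,8-dimethylnona-3,7-dien-1-yl]-3-methyloxirane-2-carbaldehyde F1. Wittig reaction with the ylide of commercial [2-(1,3-dioxolan-2-yl)ethyl]triphenylphosphonium bromide (NaHMDS, THF, −78 °C) gives the (Z)-vinyl epoxide F2. Pd(PPh3)4 under CO2 (THF, rt) converts it, through a π-allyl palladium alkoxide and double inversion, into the vinyl cyclic carbonate F3 with retention (Trost's cis-hydroxylation equivalent). Diimide (2-nitrobenzenesulfonyl hydrazide, Et3N, CH2Cl2) then reduces only the disubstituted alkene and the route is rejoined at 7.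

- **Step 5 (hydroxymethylation with formyl-ylide trapping).** Ylide 9 may be too sluggish, allowing dehydration or epimerisation of 10, or double homologation. Fallback: set out from aldehyde 8, run the same hydroxymethylation, but trap 10 with methyl (triphenylphosphoranylidene)acetate (the precedented trapping mode) to give the hydroxy enoate F4. Copper hydride conjugate reduction (cat. Stryker's reagent, PMHS, t-BuOH) gives the saturated hydroxy ester F5. This lactonises (cat. PPTS, PhMe, 60 °C) to the δ-lactone F6. DIBAL-H (1.1 equiv, CH2Cl2, −78 °C) then gives lactol 13, where the route is rejoined.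

- **Step 7 (one-pot Knoevenagel/oxa-Michael/methylenation).** The Knoevenagel condensation of an enolisable lactol may be inefficient, the amine salt may attack the carbonate, or the trans selectivity may be low. Fallback: set out from lactol 13. Wittig reaction with ethyl (triphenylphosphoranylidene)acetate gives the hydroxy enoate F7. Catalytic KOt-Bu (THF, 0 °C) equilibrates the oxa-Michael adduct to the trans-oxanyl acetate F8. LDA (−78 °C) followed by Eschenmoser's salt gives the Mannich base F9. MeI gives the ammonium iodide F10, and NaHCO3 eliminates trimethylamine to give 17, where the route is rejoined.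

## Further compounds

F1 | step 3 | (2S,3R)-3-[(3E)-4,8-dimethylnona-3,7-dien-1-yl]-3-methyloxirane-2-carbaldehyde | O=C[C@H]1O[C@]1(C)CC/C=C(\C)CCC=C(C)C
F2 | step 3 | 2-[(2Z)-3-[(2R,3R)-3-[(3E)-4,8-dimethylnona-3,7-dien-1-yl]-3-methyloxiran-2-yl]prop-2-en-1-yl]-1,3-dioxolane | C1COC(C/C=C\[C@H]2O[C@]2(C)CC/C=C(\C)CCC=C(C)C)O1
F3 | step 3 | (4R,5R)-4-[(3E)-4,8-dimethylnona-3,7-dien-1-yl]-5-[3-(1,3-dioxolan-2-yl)prop-1-en-1-yl]-4-methyl-1,3-dioxolan-2-one (E/Z mixture) | C1COC(CC=C[C@H]2OC(=O)O[C@]2(C)CC/C=C(\C)CCC=C(C)C)O1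
F4 | step 5 | methyl (2E,4S)-6-[(4R,5R)-5-[(3E)-4,8-dimethylnona-3,7-dien-1-yl]-5-methyl-2-oxo-1,3-dioxolan-4-yl]-4-(hydroxymethyl)hex-2-enoate | COC(=O)/C=C/[C@@H](CO)CC[C@H]1OC(=O)O[C@]1(C)CC/C=C(\C)CCC=C(C)C
F5 | step 5 | methyl (4S)-6-[(4R,5R)-5-[(3E)-4,8-dimethylnona-3,7-dien-1-yl]-5-methyl-2-oxo-1,3-dioxolan-4-yl]-4-(hydroxymethyl)hexanoate | COC(=O)CC[C@@H](CO)CC[C@H]1OC(=O)O[C@]1(C)CC/C=C(\C)CCC=C(C)C
F6 | step 5 | (5S)-5-{2-[(4R,5R)-5-[(3E)-4,8-dimethylnona-3,7-dien-1-yl]-5-methyl-2-oxo-1,3-dioxolan-4-yl]ethyl}oxan-2-one | O=C1CC[C@H](CC[C@H]2OC(=O)O[C@]2(C)CC/C=C(\C)CCC=C(C)C)CO1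
F7 | step 7 | ethyl (2E,6R)-8-[(4R,5R)-5-[(3E)-4,8-dimethylnona-3,7-dien-1-yl]-5-methyl-2-oxo-1,3-dioxolan-4-yl]-6-(hydroxymethyl)oct-2-enoate | CCOC(=O)/C=C/CC[C@@H](CO)CC[C@H]1OC(=O)O[C@]1(C)CC/C=C(\C)CCC=C(C)C
F8 | step 7 | ethyl 2-[(2R,5R)-5-{2-[(4R,5R)-5-[(3E)-4,8-dimethylnona-3,7-dien-1-yl]-5-methyl-2-oxo-1,3-dioxolan-4-yl]ethyl}oxan-2-yl]acetate | CCOC(=O)C[C@H]1CC[C@H](CC[C@H]2OC(=O)O[C@]2(C)CC/C=C(\C)CCC=C(C)C)CO1
F9 | step 7 | ethyl 3-(dimethylamino)-2-[(2R,5R)-5-{2-[(4R,5R)-5-[(3E)-4,8-dimethylnona-3,7-dien-1-yl]-5-methyl-2-oxo-1,3-dioxolan-4-yl]ethyl}oxan-2-yl]propanoate | CCOC(=O)C(CN(C)C)[C@H]1CC[C@H](CC[C@H]2OC(=O)O[C@]2(C)CC/C=C(\C)CCC=C(C)C)CO1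
F10 | step 7 | 3-ethoxy-N,N,N-trimethyl-3-oxo-2-[(2R,5R)-5-{2-[(4R,5R)-5-[(3E)-4,8-dimethylnona-3,7-dien-1-yl]-5-methyl-2-oxo-1,3-dioxolan-4-yl]ethyl}oxan-2-yl]propan-1-aminium iodide | CCOC(=O)C(C[N+](C)(C)C)[C@H]1CC[C@H](CC[C@H]2OC(=O)O[C@]2(C)CC/C=C(\C)CCC=C(C)C)CO1.[I-]
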